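**Retrosynthetic overview**
The target is (2S)-8-hydroxy-5,6,7,3',4'-pentamethoxyflavanone; the last disconnections are the C8 O-benzyl ether (hydrogenolysis) and the C2 stereocentre (asymmetric hydrogenation of the flavone C2=C3 bond, C4 re-oxidised).
Ring C is cut at C3–C4 and O1–C8a: a [3+3] annulation of a C,O-dinucleophile (lithium enolate of 3,4-dimethoxyacetophenone: C3 and O1) with a 1,3-dielectrophile (3-(benzyloxy)-2-fluoro-4,5,6-trimethoxybenzoyl chloride: C4 and C8a) gives the complete flavone in one flask.
Enabling feature: the C4 carbonyl sits on C4a of ring A, ortho to C8a; after C-acylation the 1,3-diketonate holds O1 in a six-membered array over C8a and the carbonyl stabilises the Meisenheimer adduct, so a fluorine on C8a (lost in the same step) is displaced while the C5 methoxy group is not.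
The ring A piece comes from 5-fluoro-1,2,3-trimethoxybenzene by two fluorine-directed ortho-lithiations (C8–O first, then the C4 carboxyl).
Ring order: rings A and B are bought as benzenes; ring C is the only ring formed (step 5) and is then reduced at C2–C3.

Key step: step 5

Assumption: 5-fluoro-1,2,3-trimethoxybenzene is taken as a purchasable fluoroarene; its two ring hydrogens are equivalent, so the first lithiation has no regiochemical issue.

**Step 1**
Reactants: 1 5-fluoro-1,2,3-trimethoxybenzene
Product: 4 6-fluoro-2,3,4-trimethoxyphenol, via aryllithium 2 (not isolated), via arylboronate 3 (not isolated)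
Conditions: n-BuLi, THF, -78 °C; B(OMe)3, -78 to 0 °C; 30% H2O2, 0 °C to rt
Reagents that add atoms: hydrogen peroxide, OO
Why: Directed ortho-metalation at the carbon flanked by F and OMe, borylation of aryllithium 2 and oxidative aryl migration from boron to oxygen in boronate 3 should install the future C8 oxygen.

**Step 2**
Reactants: 4 6-fluoro-2,3,4-trimethoxyphenol
Product: 5 2-(benzyloxy)-1-fluoro-3,4,5-trimethoxybenzene
Conditions: BnBr, K2CO3, DMF, rt
Reagents that add atoms: benzyl bromide, BrCc1ccccc1
Why: Williamson ether synthesis on the phenoxide; the benzyl ether masks the C8 oxygen through the lithiation, acylation, hydrogenation and oxidation steps and can be removed later without acid or base.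

**Step 3**
Reactants: 5 2-(benzyloxy)-1-fluoro-3,4,5-trimethoxybenzene
Product: 7 3-(benzyloxy)-2-fluoro-4,5,6-trimethoxybenzoic acid, via aryllithium 6 (not isolated)
Conditions: lithium 2,2,6,6-tetramethylpiperidide, THF, -78 °C; CO2, -78 °C to rt; aq. HCl work-up
Reagents that add atoms: carbon dioxide, O=C=O
Why: Directed ortho-metalation: the one remaining ring hydrogen lies between F and OMe and should be removed by the hindered amide base in preference to the benzylic CH2, and carboxylation of aryllithium 6 places the future C4 carbon.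

**Step 4**
Reactants: 7 3-(benzyloxy)-2-fluoro-4,5,6-trimethoxybenzoic acid
Product: 8 3-(benzyloxy)-2-fluoro-4,5,6-trimethoxybenzoyl chloride
Conditions: (COCl)2, DMF (cat.), CH2Cl2, 0 °C to rt; used crude
Reagents that add atoms: oxalyl chloride, O=C(Cl)C(Cl)=O
Why: Acid chloride formation through the Vilsmeier-type chloroiminium catalyst, conditions that aryl methyl and benzyl ethers should tolerate.

**Step 5**
Reactants: 8 3-(benzyloxy)-2-fluoro-4,5,6-trimethoxybenzoyl chloride; 9 1-(3,4-dimethoxyphenyl)ethan-1-one
Product: 12 8-(benzyloxy)-2-(3,4-dimethoxyphenyl)-5,6,7-trimethoxy-4H-chromen-4-one, via lithium enolate 10 (not isolated), via 1,3-diketone 11 (not isolated)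
Conditions: 9 (2.0 equiv), LiN(SiMe3)2 (2.0 equiv), THF, -78 °C; 8, -78 to 0 °C; then DMF, 110 °C (THF distilled off), one flask
Reagents that add atoms: none
Why: Lithium enolate 10 is C-acylated by acid chloride 8 (Claisen-type acylation, C3–C4), the second equivalent of enolate deprotonates diketone 11, and on heating in DMF the diketonate oxygen on the carbon bearing ring B adds to C8a and fluoride leaves (addition–elimination, SNAr, O1–C8a). The closest known reaction types are the one-pot C-acylation of ketone lithium enolates with aroyl chlorides and the base-mediated cyclisation of 1-(2-fluoroaryl)-1,3-diketones to flavones. Ring C closes by 6-exo-trig ipso attack (counted along the C8a–C8 π bond) through a Meisenheimer adduct stabilised by the C4 carbonyl; C-attack of the diketonate would need a four-membered ring and is not available. No stereocentre is formed, since the flavone is planar; C2 is set in step 6. The step needs substitution at C8a–F and not at the other ortho carbon C5–OMe, which fluoride's far better nucleofugality in SNAr should secure, and C- over O-acylation, which the lithium enolate in THF and transacylation of any enol ester by the excess enolate should secure.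

**Step 6**
Reactants: 12 8-(benzyloxy)-2-(3,4-dimethoxyphenyl)-5,6,7-trimethoxy-4H-chromen-4-one
Product: 14 (2S,4S)-8-(benzyloxy)-2-(3,4-dimethoxyphenyl)-5,6,7-trimethoxy-3,4-dihydro-2H-chromen-4-ol, via flavanone 13 (not isolated)
Conditions: Ru(cod)(2-methylallyl)2 (5 mol%), (R,R)-SINpEt·HBF4 [1,3-bis((R)-1-(naphthalen-1-yl)ethyl)imidazolinium tetrafluoroborate] (10 mol%), KOt-Bu (12 mol%), H2 (100 bar), toluene, 25 to 40 °C, run to full uptake
Reagents that add atoms: none
Why: Ru–NHC-catalysed enantioselective hydrogenation, a reaction type established for flavones: the chiral carbene ligand should select one enantiotopic face of the C2=C3 bond and so set C2 as S (the ligand antipode is taken if the opposite sense is found on this substrate), and the ketone of 13 is then reduced to the cis alcohol, a centre that step 7 removes again.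

**Step 7**
Reactants: 14 (2S,4S)-8-(benzyloxy)-2-(3,4-dimethoxyphenyl)-5,6,7-trimethoxy-3,4-dihydro-2H-chromen-4-ol
Product: 13 (2S)-8-(benzyloxy)-2-(3,4-dimethoxyphenyl)-5,6,7-trimethoxy-2,3-dihydro-4H-chromen-4-one
Conditions: Dess–Martin periodinane, CH2Cl2, 0 °C to rt
Reagents that add atoms: none
Why: Dess–Martin oxidation of the secondary benzylic alcohol should return the C4 ketone without base, so C2 is not exposed to ring opening by retro-oxa-Michael reaction, and the benzyl ether keeps ring A from reacting as an oxidisable phenol.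

**Step 8**
Reactants: 13 (2S)-8-(benzyloxy)-2-(3,4-dimethoxyphenyl)-5,6,7-trimethoxy-2,3-dihydro-4H-chromen-4-one
Product: 15 (2S)-2-(3,4-dimethoxyphenyl)-8-hydroxy-5,6,7-trimethoxy-2,3-dihydro-4H-chromen-4-one
Conditions: H2 (1 atm), Pd/C (10%), EtOAc, rt
Reagents that add atoms: none
Why: Hydrogenolysis of the aryl benzyl ether under neutral conditions, where the O-benzyl bond should cleave much faster than the cyclic C2–O1 bond or the aryl ketone, frees the C8 hydroxyl and leaves C2 untouched.

**Compound list**
1 | 5-fluoro-1,2,3-trimethoxybenzene | COc1cc(F)cc(OC)c1OC | starting material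
2 | (6-fluoro-2,3,4-trimethoxyphenyl)lithium | [Li]c1c(F)cc(OC)c(OC)c1OC | intermediate
3 | dimethyl (6-fluoro-2,3,4-trimethoxyphenyl)boronate | COB(OC)c1c(F)cc(OC)c(OC)c1OC | intermediate
4 | 6-fluoro-2,3,4-trimethoxyphenol | Oc1c(F)cc(OC)c(OC)c1OC | intermediate
5 | 2-(benzyloxy)-1-fluoro-3,4,5-trimethoxybenzene | COc1cc(F)c(OCc2ccccc2)c(OC)c1OC | intermediate
6 | [3-(benzyloxy)-2-fluoro-4,5,6-trimethoxyphenyl]lithium | [Li]c1c(F)c(OCc2ccccc2)c(OC)c(OC)c1OC | intermediate
7 | 3-(benzyloxy)-2-fluoro-4,5,6-trimethoxybenzoic acid | OC(=O)c1c(F)c(OCc2ccccc2)c(OC)c(OC)c1OC | intermediate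
8 | 3-(benzyloxy)-2-fluoro-4,5,6-trimethoxybenzoyl chloride | ClC(=O)c1c(F)c(OCc2ccccc2)c(OC)c(OC)c1OC | intermediate
9 | 1-(3,4-dimethoxyphenyl)ethan-1-one | CC(=O)c1ccc(OC)c(OC)c1 | starting material
10 | lithium 1-(3,4-dimethoxyphenyl)ethen-1-olate | [Li]OC(=C)c1ccc(OC)c(OC)c1 | intermediate
11 | 1-[3-(benzyloxy)-2-fluoro-4,5,6-trimethoxyphenyl]-3-(3,4-dimethoxyphenyl)propane-1,3-dione (present as its lithium enolate) | COc1ccc(C(=O)CC(=O)c2c(F)c(OCc3ccccc3)c(OC)c(OC)c2OC)cc1OC | intermediate
12 | 8-(benzyloxy)-2-(3,4-dimethoxyphenyl)-5,6,7-trimethoxy-4H-chromen-4-one | COc1ccc(-c2cc(=O)c3c(OC)c(OC)c(OC)c(OCc4ccccc4)c3o2)cc1OC | intermediate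
13 | (2S)-8-(benzyloxy)-2-(3,4-dimethoxyphenyl)-5,6,7-trimethoxy-2,3-dihydro-4H-chromen-4-one | COc1ccc([C@@H]2CC(=O)c3c(c(OCc4ccccc4)c(OC)c(OC)c3OC)O2)cc1OC | intermediate
14 | (2S,4S)-8-(benzyloxy)-2-(3,4-dimethoxyphenyl)-5,6,7-trimethoxy-3,4-dihydro-2H-chromen-4-ol | COc1ccc([C@@H]2C[C@H](O)c3c(c(OCc4ccccc4)c(OC)c(OC)c3OC)O2)cc1OC | intermediate
15 | (2S)-2-(3,4-dimethoxyphenyl)-8-hydroxy-5,6,7-trimethoxy-2,3-dihydro-4H-chromen-4-one | COc1ccc([C@@H]2CC(=O)c3c(c(O)c(OC)c(OC)c3OC)O2)cc1OC | target

**Step count and risks**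
Total step count: 8. Longest linear sequence: 8 steps (1 to 15); ketone 9 enters at step 5.

Steps most likely to fail:

Step 5. The enolate may be O-acylated or acylated twice, and the ipso-substitution at the electron-rich C–F carbon may be slow when the crude lithium diketonate is heated, so that material stalls at 11 or loses the benzyl group. The fallback sets out from 8 and returns at 11, making the C3–C4 bond by a different reaction. Acyl Sonogashira coupling of 8 with 4-ethynyl-1,2-dimethoxybenzene (PdCl2(PPh3)2, CuI, Et3N, THF, rt) should give the ynone 1-[3-(benzyloxy)-2-fluoro-4,5,6-trimethoxyphenyl]-3-(3,4-dimethoxyphenyl)prop-2-yn-1-one F1. Conjugate addition of pyrrolidine (EtOH, rt) should give the enaminone 1-[3-(benzyloxy)-2-fluoro-4,5,6-trimethoxyphenyl]-3-(3,4-dimethoxyphenyl)-3-(pyrrolidin-1-yl)prop-2-en-1-one F2. Hydrolysis (aq. HCl, THF) should give pure 11, which is then cyclised on its own as the caesium diketonate (Cs2CO3, DMSO, 120 °C) to 12.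

Step 6. Facial discrimination may be poor on this hindered, peri-methoxylated flavone, reduction may be incomplete, or the benzyl group may be attacked. A mixture of 13 and 14 is harmless, since step 7 converges both to 13. The fallback sets out from 12 and returns at 13. Conjugate hydride reduction (LiBH(s-Bu)3, THF, -78 °C) should give racemic 8-(benzyloxy)-2-(3,4-dimethoxyphenyl)-5,6,7-trimethoxy-2,3-dihydro-4H-chromen-4-one F3. Kinetic resolution by asymmetric transfer hydrogenation (RhCl(Cp*)(TsDPEN), the enantiomer that consumes the (2R)-ketone, HCO2H–Et3N, EtOAc) should reduce the unwanted enantiomer to (2R,4R)-8-(benzyloxy)-2-(3,4-dimethoxyphenyl)-5,6,7-trimethoxy-3,4-dihydro-2H-chromen-4-ol F4 and leave 13, which is separated and taken to step 8.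

Step 3. The base may deprotonate the benzylic CH2 (followed by [1,2]-Wittig rearrangement), or aryllithium 6 may lose LiF to an aryne on warming. The fallback sets out from 5 and returns at 7 by electrophilic substitution instead of metalation. Vilsmeier–Haack formylation (POCl3, DMF, 70 °C) at the single free ring position, para to one methoxy group and ortho to another, should give 3-(benzyloxy)-2-fluoro-4,5,6-trimethoxybenzaldehyde F5. Pinnick oxidation (NaClO2, NaH2PO4, 2-methylbut-2-ene, t-BuOH–H2O) should give 7.

**Further compounds**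
F1 | step 5 | 1-[3-(benzyloxy)-2-fluoro-4,5,6-trimethoxyphenyl]-3-(3,4-dimethoxyphenyl)prop-2-yn-1-one | COc1ccc(C#CC(=O)c2c(F)c(OCc3ccccc3)c(OC)c(OC)c2OC)cc1OC
F2 | step 5 | 1-[3-(benzyloxy)-2-fluoro-4,5,6-trimethoxyphenyl]-3-(3,4-dimethoxyphenyl)-3-(pyrrolidin-1-yl)prop-2-en-1-one | COc1ccc(C(=CC(=O)c2c(F)c(OCc3ccccc3)c(OC)c(OC)c2OC)N2CCCC2)cc1OC
F3 | step 6 | racemic 8-(benzyloxy)-2-(3,4-dimethoxyphenyl)-5,6,7-trimethoxy-2,3-dihydro-4H-chromen-4-one | COc1ccc(C2CC(=O)c3c(c(OCc4ccccc4)c(OC)c(OC)c3OC)O2)cc1OC
F4 | step 6 | (2R,4R)-8-(benzyloxy)-2-(3,4-dimethoxyphenyl)-5,6,7-trimethoxy-3,4-dihydro-2H-chromen-4-ol | COc1ccc([C@H]2C[C@@H](O)c3c(c(OCc4ccccc4)c(OC)c(OC)c3OC)O2)cc1OC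
F5 | step 3 | 3-(benzyloxy)-2-fluoro-4,5,6-trimethoxybenzaldehyde | O=Cc1c(F)c(OCc2ccccc2)c(OC)c(OC)c1OC
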